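**Retrosynthetic overview**
- The strategy rests on the 2,2-dimethyl-2H-pyran ring (O1–C2–C3=C4–C4a–C8a) fused to the benzoyl-bearing ring: it is a prenyl group on C4a (C4–C3=C2Me2) that has lost two hydrogens and closed onto the C8a oxygen, so the O1–C2 bond is cut last, back to the ortho-prenyl triphenol 11.
- 11 comes from the tris-MOM ketone 10 and carbinol 9; the aryl–C(O) bond to the 2-hydroxy-4,6-dimethoxyphenyl ring is cut to aryllithium 8 (from MOM ether 7) and aldehyde 5.
- 5 comes from bromide 3 by Stille prenylation; 3 comes from regioselective bromination of bis-MOM 3,5-dihydroxybenzaldehyde 2, which fixes the prenyl group at the future C4a.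
- Ring order: both benzene rings are bought; the pyran ring is the only ring made, and it is made in the last step.

Key step: step 8

Remark: the target has no stereogenic centre or axis, so it is a single achiral compound and needs no enantiocontrol; the only stereocentre on the way (the carbinol carbon of 9) is formed racemic and removed by oxidation.

**Route**

Step 1
Reactants: 1 3,5-dihydroxybenzaldehyde
Product: 2 3,5-bis(methoxymethoxy)benzaldehyde
Conditions: NaH (2.4 equiv), MOMCl (2.4 equiv), THF–DMF, 0 °C → rt
Reagents that add atoms: chloromethyl methyl ether, COCCl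
Why: Williamson-type O-alkylation (MOM protection) of both phenoxides should proceed cleanly, since the aldehyde has no enolisable position and is inert to the phenoxide and the alkylating agent.

Step 2
Reactants: 2 3,5-bis(methoxymethoxy)benzaldehyde
Product: 3 2-bromo-3,5-bis(methoxymethoxy)benzaldehyde
Conditions: NBS (1.0 equiv), MeCN, 0 °C → rt, dark
Reagents that add atoms: N-bromosuccinimide, O=C1CCC(=O)N1Br
Why: Electrophilic aromatic bromination should go to C2, which is para to one OMOM and ortho to the other, rather than to the more hindered C4 between the two OMOM groups, as is usual for 3,5-dialkoxybenzaldehydes; one equivalent of NBS under near-neutral conditions spares the MOM acetals and avoids 2,6-dibromination.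

Step 3
Reactants: 3 2-bromo-3,5-bis(methoxymethoxy)benzaldehyde; 4 tributyl(3-methylbut-2-en-1-yl)stannane
Product: 5 3,5-bis(methoxymethoxy)-2-(3-methylbut-2-en-1-yl)benzaldehyde
Conditions: Pd(PPh3)4 (5 mol%), degassed DMF, 100 °C
Reagents that add atoms: none
Why: Stille cross-coupling should work because the ortho-formyl group eases oxidative addition, the aryl(allyl)palladium intermediate reductively eliminates at the unsubstituted allyl terminus to give the linear prenyl arene, and the neutral conditions tolerate the aldehyde and the MOM ethers.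

Step 4
Reactants: 6 3,5-dimethoxyphenol
Product: 7 1,3-dimethoxy-5-(methoxymethoxy)benzene
Conditions: NaH (1.2 equiv), MOMCl (1.2 equiv), THF, 0 °C → rt
Reagents that add atoms: chloromethyl methyl ether, COCCl
Why: MOM protection (Williamson-type O-alkylation) masks the phenol and installs the directing group needed for the metalation in step 5.

Step 5
Reactants: 7 1,3-dimethoxy-5-(methoxymethoxy)benzene; 5 3,5-bis(methoxymethoxy)-2-(3-methylbut-2-en-1-yl)benzaldehyde
Product: 9 [3,5-bis(methoxymethoxy)-2-(3-methylbut-2-en-1-yl)phenyl][2,4-dimethoxy-6-(methoxymethoxy)phenyl]methanol (racemic), via aryllithium 8 (not isolated)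
Conditions: 7 (1.5 equiv), n-BuLi (1.4 equiv), TMEDA, THF, 0 °C, 1 h; then 5 (1.0 equiv), −78 → 0 °C; H2O
Reagents that add atoms: none
Why: Directed ortho-metalation followed by 1,2-addition of the aryllithium to the non-enolisable aldehyde should work because OMOM directs more strongly than OMe, so deprotonation occurs at the site flanked by OMOM and OMe rather than between the two methoxy groups; the carbinol centre forms without control (racemic) and is removed in step 6.

Step 6
Reactants: 9 [3,5-bis(methoxymethoxy)-2-(3-methylbut-2-en-1-yl)phenyl][2,4-dimethoxy-6-(methoxymethoxy)phenyl]methanol (racemic)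
Product: 10 [3,5-bis(methoxymethoxy)-2-(3-methylbut-2-en-1-yl)phenyl][2,4-dimethoxy-6-(methoxymethoxy)phenyl]methanone
Conditions: Dess–Martin periodinane (1.5 equiv), pyridine, CH2Cl2, 0 °C → rt
Reagents that add atoms: none
Why: Dess–Martin oxidation of the doubly benzylic secondary alcohol should give the hindered tri-ortho-substituted benzophenone, and the buffered, non-acidic conditions leave the trisubstituted alkene and the MOM acetals untouched.

Step 7
Reactants: 10 [3,5-bis(methoxymethoxy)-2-(3-methylbut-2-en-1-yl)phenyl][2,4-dimethoxy-6-(methoxymethoxy)phenyl]methanone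
Product: 11 [3,5-dihydroxy-2-(3-methylbut-2-en-1-yl)phenyl](2-hydroxy-4,6-dimethoxyphenyl)methanone
Conditions: HCl (1.25 M in MeOH), rt → 40 °C, monitored and stopped at full conversion
Reagents that add atoms: none
Why: Acid-catalysed transacetalisation of the three aryl MOM ethers to methanol should free the phenols, while dilute acid at low temperature is too mild for Markovnikov addition of the freed ortho hydroxyl to the prenyl alkene and leaves the methyl ethers intact.

Step 8
Reactants: 11 [3,5-dihydroxy-2-(3-methylbut-2-en-1-yl)phenyl](2-hydroxy-4,6-dimethoxyphenyl)methanone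
Product: 13 (2-hydroxy-4,6-dimethoxyphenyl)(7-hydroxy-2,2-dimethyl-2H-chromen-5-yl)methanone, via ortho-quinone methide 12 (not isolated)
Conditions: DDQ (1.05 equiv), dry 1,4-dioxane (0.01 M), 80 °C
Reagents that add atoms: none
Why: DDQ should take hydride from C4, the benzylic and allylic CH2 of the prenyl group, with the developing cation stabilised by the ortho C8a and para C7 hydroxyls, and loss of the C8a–OH proton gives the ortho-quinone methide 12, in which O=C8a–C4a=C4–C3=C2Me2 is a 1-oxatriene. Thermal disrotatory oxa-6π electrocyclisation of the Z-configured 12 then forms the O1–C2 bond, closes the six-membered pyran ring and restores the aromaticity of the carbocycle. The closest known reaction type is the DDQ cyclodehydrogenation of ortho-prenylphenols to 2,2-dimethyl-2H-chromenes. No stereocentre is created, because C2 carries two methyl groups. The step needs regioselective closure and chemoselective oxidation: only the C8a hydroxyl is ortho to the prenyl group (the C7 hydroxyl can relay electrons but cannot cyclise), the ring-A phenol is hydrogen-bonded to the ketone and has no benzylic C–H, and one equivalent of DDQ at high dilution limits over-oxidation and intermolecular capture of 12.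

**Compound list**
1 | 3,5-dihydroxybenzaldehyde | O=Cc1cc(O)cc(O)c1 | starting material
2 | 3,5-bis(methoxymethoxy)benzaldehyde | COCOc1cc(C=O)cc(OCOC)c1 | intermediate
3 | 2-bromo-3,5-bis(methoxymethoxy)benzaldehyde | COCOc1cc(C=O)c(Br)c(OCOC)c1 | intermediate
4 | tributyl(3-methylbut-2-en-1-yl)stannane | CCCC[Sn](CCCC)(CCCC)CC=C(C)C | starting material
5 | 3,5-bis(methoxymethoxy)-2-(3-methylbut-2-en-1-yl)benzaldehyde | COCOc1cc(C=O)c(CC=C(C)C)c(OCOC)c1 | intermediate
6 | 3,5-dimethoxyphenol | COc1cc(O)cc(OC)c1 | starting material
7 | 1,3-dimethoxy-5-(methoxymethoxy)benzene | COCOc1cc(OC)cc(OC)c1 | intermediate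
8 | [2,4-dimethoxy-6-(methoxymethoxy)phenyl]lithium (not isolated) | [Li]c1c(OC)cc(OC)cc1OCOC | intermediate
9 | [3,5-bis(methoxymethoxy)-2-(3-methylbut-2-en-1-yl)phenyl][2,4-dimethoxy-6-(methoxymethoxy)phenyl]methanol (racemic) | COCOc1cc(OC)cc(OC)c1C(O)c1cc(OCOC)cc(OCOC)c1CC=C(C)C | intermediate
10 | [3,5-bis(methoxymethoxy)-2-(3-methylbut-2-en-1-yl)phenyl][2,4-dimethoxy-6-(methoxymethoxy)phenyl]methanone | COCOc1cc(OC)cc(OC)c1C(=O)c1cc(OCOC)cc(OCOC)c1CC=C(C)C | intermediate
11 | [3,5-dihydroxy-2-(3-methylbut-2-en-1-yl)phenyl](2-hydroxy-4,6-dimethoxyphenyl)methanone | COc1cc(O)c(C(=O)c2cc(O)cc(O)c2CC=C(C)C)c(OC)c1 | intermediate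
12 | (6Z)-3-hydroxy-5-(2-hydroxy-4,6-dimethoxybenzoyl)-6-(3-methylbut-2-en-1-ylidene)cyclohexa-2,4-dien-1-one (ortho-quinone methide, not isolated) | COc1cc(O)c(C(=O)C2=CC(O)=CC(=O)/C2=C\C=C(C)C)c(OC)c1 | intermediate
13 | (2-hydroxy-4,6-dimethoxyphenyl)(7-hydroxy-2,2-dimethyl-2H-chromen-5-yl)methanone | COc1cc(O)c(C(=O)c2cc(O)cc3c2C=CC(C)(C)O3)c(OC)c1 | target

**Step count**
Total steps: 8. Longest linear sequence: 7 (steps 1, 2, 3, 5, 6, 7, 8); step 4 is a one-step side branch.

**Steps most likely to fail**

1. Step 8. What may go wrong: over-oxidation of the electron-rich phenols, intermolecular capture or oligomerisation of the quinone methide, or adduct formation with the reagent, leading to low recovery of chromene. Fallback: the ring would be closed by selenium chemistry, setting out from 11 and returning at 13. PhSeCl (CH2Cl2, −78 °C) should form a seleniranium ion on the prenyl alkene, which the C8a hydroxyl opens at the tertiary carbon (6-endo, Markovnikov) to give racemic (2-hydroxy-4,6-dimethoxyphenyl)[7-hydroxy-2,2-dimethyl-3-(phenylselanyl)-3,4-dihydro-2H-chromen-5-yl]methanone F1. Oxidation with H2O2 (THF, 0 °C → rt) should give the selenoxide (2-hydroxy-4,6-dimethoxyphenyl)[7-hydroxy-2,2-dimethyl-3-(phenylseleninyl)-3,4-dihydro-2H-chromen-5-yl]methanone F2, which is not isolated. Its syn-elimination can only run towards C4, since C2 carries no hydrogen, and should deliver 13.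

2. Step 3. What may go wrong: allylic transposition during transmetalation or reductive elimination (giving the 1,1-dimethylallyl isomer), slow oxidative addition at the doubly ortho-substituted bromide with protodebromination, or palladium-mediated allyl transfer to the aldehyde. Fallback: the prenyl group would be introduced through an aryllithium, setting out from 3 and returning at 5. Acetalisation (HC(OMe)3, PPTS cat., MeOH, rt) should give 2-bromo-1-(dimethoxymethyl)-3,5-bis(methoxymethoxy)benzene F3. Bromine–lithium exchange (n-BuLi, THF, −78 °C) should give [2-(dimethoxymethyl)-4,6-bis(methoxymethoxy)phenyl]lithium F4, not isolated. Copper-catalysed SN2 alkylation with prenyl bromide (CuBr·SMe2 10 mol%, −78 → 0 °C) should give 1-(dimethoxymethyl)-3,5-bis(methoxymethoxy)-2-(3-methylbut-2-en-1-yl)benzene F5. Mild hydrolysis of the dimethyl acetal (PPTS, acetone–H2O, rt), which the aryl MOM ethers should survive, returns 5.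

3. Step 7. What may go wrong: acid-catalysed addition of the freed C8a hydroxyl to the prenyl alkene (chroman formation) competing with MOM cleavage, or incomplete removal of the three MOM groups. Fallback: the cyclisation would be accepted and driven to completion, setting out from 10 and returning at 13. p-TsOH·H2O in MeOH–toluene at 60 °C should remove the MOM groups and close the ring to (2-hydroxy-4,6-dimethoxyphenyl)(7-hydroxy-2,2-dimethyl-3,4-dihydro-2H-chromen-5-yl)methanone F6. DDQ (1,4-dioxane, reflux) should then dehydrogenate the chroman to the chromene by hydride abstraction from benzylic C4 (activated by O1 and the C7 hydroxyl) and proton loss from C3, giving 13.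

**Further compounds**
F1 | step 8 | (2-hydroxy-4,6-dimethoxyphenyl)[7-hydroxy-2,2-dimethyl-3-(phenylselanyl)-3,4-dihydro-2H-chromen-5-yl]methanone (racemic) | COc1cc(O)c(C(=O)c2cc(O)cc3c2CC([Se]c2ccccc2)C(C)(C)O3)c(OC)c1
F2 | step 8 | (2-hydroxy-4,6-dimethoxyphenyl)[7-hydroxy-2,2-dimethyl-3-(phenylseleninyl)-3,4-dihydro-2H-chromen-5-yl]methanone (diastereomer mixture, not isolated) | COc1cc(O)c(C(=O)c2cc(O)cc3c2CC([Se](=O)c2ccccc2)C(C)(C)O3)c(OC)c1
F3 | step 3 | 2-bromo-1-(dimethoxymethyl)-3,5-bis(methoxymethoxy)benzene | COCOc1cc(OCOC)c(Br)c(C(OC)OC)c1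
F4 | step 3 | [2-(dimethoxymethyl)-4,6-bis(methoxymethoxy)phenyl]lithium (not isolated) | [Li]c1c(C(OC)OC)cc(OCOC)cc1OCOC
F5 | step 3 | 1-(dimethoxymethyl)-3,5-bis(methoxymethoxy)-2-(3-methylbut-2-en-1-yl)benzene | COCOc1cc(OCOC)c(CC=C(C)C)c(C(OC)OC)c1
F6 | step 7 | (2-hydroxy-4,6-dimethoxyphenyl)(7-hydroxy-2,2-dimethyl-3,4-dihydro-2H-chromen-5-yl)methanone | COc1cc(O)c(C(=O)c2cc(O)cc3c2CCC(C)(C)O3)c(OC)c1
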